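**Remark (assumption).** Labdane numbering is used throughout: C1–C10 are the decalin carbons, C11–C16 the side chain, C17 the methyl on C8, C18 and C19 the two carbons on C4, and C20 the methyl on C10. The target is taken as (3R,4S,5R,6R,10S,13E), i.e. 3α-O-acyl, 4β-CH2O-acyl (C19), 5α-H, 6β-OH, 10β-CH3.

## Retrosynthetic overview

1. The target comes from tetraol 28 by allylic oxidation at C15, selective isovalerylation of 3-OH and 19-OH, and Pinnick oxidation; 28 comes from LiAlH4 opening of the 19,6β-olide 27.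
2. Enabling feature: C19 (on C4) and the 6β-oxygen (on C6) are syn-diaxial on the β-face of the decalin, i.e. cis across the C4–C5 bond, so they can be one γ-lactone. In the open-chain precursor this lactone is an α-methylbutenolide whose ring double bond is C4=C5 and whose stereocentre C6 carries the chain C7–C8=C9 that becomes ring B.
3. Key disconnection: C3–C4 and C5–C10 by an intramolecular Diels–Alder reaction of that butenolide with an (E,E)-dienylboronate (C3 carried as C–B, oxidised afterwards). Rings A and B form together in this step; before it only the temporary butenolide ring exists.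
4. Precursor 24 is assembled from three pieces: the (Z)-tetrasubstituted C8=C9 alkene (carbomagnesiation/iodination of but-2-yn-1-ol, side chain by hydroboration/Cu-catalysed addition to methyl but-2-ynoate), the C5–C7 unit from (R)-glycidyl butanoate (Negishi), and the diene (carboalumination, Suzuki); the butenolide is closed last (Still–Gennari, lactonisation).

Key step: step 13

## Route

Step 1
Reactants: 1 (R)-glycidyl butanoate
Product: 2 (2S)-2-hydroxy-3-iodopropyl butanoate
Conditions: LiI, AcOH, THF, 0 °C → rt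
Reagents that add atoms: lithium iodide, [Li+].[I-]
Why: Regioselective SN2 opening of the terminal epoxide carbon by iodide (halohydrin formation) leaves the stereocentre untouched, so the descriptor changes from R to S by CIP priority only.

Step 2
Reactants: 2 (2S)-2-hydroxy-3-iodopropyl butanoate
Product: 3 (2S)-2-(tert-butyldimethylsilyloxy)-3-iodopropyl butanoate
Conditions: TBSOTf, 2,6-lutidine, CH2Cl2, −78 → 0 °C
Reagents that add atoms: tert-butyldimethylsilyl trifluoromethanesulfonate, CC(C)(C)[Si](C)(C)OS(=O)(=O)C(F)(F)F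
Why: Silylation of the secondary alcohol with a silyl triflate and a hindered base is fast at low temperature and avoids acyl migration or re-closure to the epoxide.

Step 3
Reactants: 4 but-2-yn-1-ol; 5 vinylmagnesium bromide
Product: 7 (2Z)-2-ethenyl-3-iodobut-2-en-1-ol, via cyclic alkenylmagnesium alkoxide 6 (not isolated)
Conditions: CH2=CHMgBr (3 equiv), CuI (10 mol%), THF, 0 °C → reflux; then I2, −40 °C → rt
Reagents that add atoms: iodine, II
Why: Anti-carbomagnesiation of the propargylic alkoxide (Duboudin/Fallis reaction) puts the vinyl group on the carbinol-bearing alkyne carbon and magnesium on the methyl-bearing carbon in a five-membered oxamagnesacycle, and iodinolysis with retention gives the tetrasubstituted alkene with iodine cis to CH2OH, the geometry later needed for C7 cis to C10.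

Step 4
Reactants: 7 (2Z)-2-ethenyl-3-iodobut-2-en-1-ol; 8 methyl but-2-ynoate
Product: 10 methyl (2E,6Z)-6-(hydroxymethyl)-7-iodo-3-methylocta-2,6-dienoate, via B-alkyl-9-BBN adduct 9 (not isolated)
Conditions: 9-BBN, THF, 0 °C → rt; then 8, CuOAc (5 mol%), P(OPh)3 (10 mol%), KOt-Bu (10 mol%), t-BuOH, dioxane, 40 °C
Reagents that add atoms: none
Why: 9-BBN hydroborates only the monosubstituted vinyl group at its terminal carbon, and copper-catalysed syn conjugate addition of the B-alkyl borane to the ynoate with protonation gives the (E)-3-methyl-2-enoate of the side chain without touching the vinyl iodide.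

Step 5
Reactants: 10 methyl (2E,6Z)-6-(hydroxymethyl)-7-iodo-3-methylocta-2,6-dienoate
Product: 11 methyl (2E,6Z)-6-formyl-7-iodo-3-methylocta-2,6-dienoate
Conditions: MnO2 (20 equiv), CH2Cl2, rt
Reagents that add atoms: none
Why: MnO2 oxidises the allylic alcohol selectively to the enal, which also turns the hindered vinyl iodide into an activated β-iodo enal for the coupling that follows.

Step 6
Reactants: 11 methyl (2E,6Z)-6-formyl-7-iodo-3-methylocta-2,6-dienoate; 3 (2S)-2-(tert-butyldimethylsilyloxy)-3-iodopropyl butanoate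
Product: 13 methyl (2E,6Z,9R)-10-(butanoyloxy)-9-(tert-butyldimethylsilyloxy)-6-formyl-3,7-dimethyldeca-2,6-dienoate, via alkylzinc iodide 12 (not isolated)
Conditions: 3, Zn dust, LiCl, THF, 35 °C; then 11, Pd(dppf)Cl2 (5 mol%), THF, rt
Reagents that add atoms: none
Why: Zinc insertion into the primary iodide gives an ester-tolerant alkylzinc whose β-silyloxy group is a poor leaving group, and Negishi sp3–sp2 coupling at the β-iodo enal proceeds with retention of alkene geometry, placing C7 cis to the formyl carbon C10 and importing the C6 stereocentre unchanged.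

Step 7
Reactants: 13 methyl (2E,6Z,9R)-10-(butanoyloxy)-9-(tert-butyldimethylsilyloxy)-6-formyl-3,7-dimethyldeca-2,6-dienoate
Product: 15 methyl (2E,6Z,9R)-9-(tert-butyldimethylsilyloxy)-6-ethynyl-10-hydroxy-3,7-dimethyldeca-2,6-dienoate, via enyne butanoate 14 (not isolated)
Conditions: dimethyl (1-diazo-2-oxopropyl)phosphonate, K2CO3, MeOH, 0 °C → rt
Reagents that add atoms: dimethyl (1-diazo-2-oxopropyl)phosphonate, CC(=O)C(=[N+]=[N-])P(=O)(OC)OC
Why: Seyferth–Gilbert homologation with the Ohira–Bestmann reagent converts the enal into the terminal enyne, and the K2CO3/MeOH medium also removes the primary butanoate by transesterification while the methyl ester and the silyl ether are inert.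

Step 8
Reactants: 15 methyl (2E,6Z,9R)-9-(tert-butyldimethylsilyloxy)-6-ethynyl-10-hydroxy-3,7-dimethyldeca-2,6-dienoate
Product: 17 methyl (2E,6Z,9R)-9-(tert-butyldimethylsilyloxy)-10-hydroxy-6-[(1E)-1-iodoprop-1-en-2-yl]-3,7-dimethyldeca-2,6-dienoate, via alkenyl(dimethyl)alane 16 (not isolated)
Conditions: AlMe3 (4 equiv), Cp2ZrCl2 (0.5 equiv), H2O (2 equiv), CH2Cl2, −23 °C; then I2, THF, −23 → 0 °C
Reagents that add atoms: trimethylaluminium, C[Al](C)C; iodine, II
Why: Zirconium-catalysed, water-accelerated methylalumination (Negishi carboalumination, Wipf conditions) adds CH3 and Al syn across the terminal alkyne with CH3 on the internal carbon, and iodinolysis with retention gives the (E)-iodo diene with C9 trans to iodine, the low temperature sparing the esters.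

Step 9
Reactants: 17 (E)-iodo diene from step 8; 18 (E)-1,2-bis(4,4,5,5-tetramethyl-1,3,2-dioxaborolan-2-yl)ethene
Product: 19 methyl (2E,6Z,9R)-9-(tert-butyldimethylsilyloxy)-10-hydroxy-3,7-dimethyl-6-[(2E,4E)-5-(pinacolboryl)penta-2,4-dien-2-yl]deca-2,6-dienoate
Conditions: 18 (3 equiv), Pd(PPh3)4 (5 mol%), K3PO4, THF–H2O (10:1), 45 °C
Reagents that add atoms: none
Why: Suzuki–Miyaura coupling of the alkenyl iodide with an excess of the symmetrical (E)-bis(boronate) goes with retention at both partners and gives the (1E,3E)-dienylboronate in which the C10 methyl is cis to C2.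

Step 10
Reactants: 19 dienylboronate alcohol from step 9
Product: 20 methyl (2E,6Z,9R)-9-(tert-butyldimethylsilyloxy)-3,7-dimethyl-10-oxo-6-[(2E,4E)-5-(pinacolboryl)penta-2,4-dien-2-yl]deca-2,6-dienoate
Conditions: Dess–Martin periodinane, NaHCO3, CH2Cl2, 0 °C → rt
Reagents that add atoms: none
Why: Buffered Dess–Martin oxidation gives the α-silyloxy aldehyde without epimerisation at C6 and without touching the alkenylboronate.

Step 11
Reactants: 20 α-silyloxy aldehyde from step 10; 21 methyl 2-[bis(2,2,2-trifluoroethoxy)phosphoryl]propanoate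
Product: 22 dimethyl (2Z,4R,6Z,10E)-4-(tert-butyldimethylsilyloxy)-2,6,10-trimethyl-7-[(2E,4E)-5-(pinacolboryl)penta-2,4-dien-2-yl]dodeca-2,6,10-trienedioate
Conditions: 21, KN(SiMe3)2, 18-crown-6, THF, −78 °C; then 20, −78 °C
Reagents that add atoms: none
Why: Still–Gennari olefination with the bis(trifluoroethyl) phosphonate is kinetically Z-selective and puts the ester cis to C6, as needed both for lactonisation and for C19 cis to C6 in the dienophile.

Step 12
Reactants: 22 (Z)-γ-silyloxy enoate from step 11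
Product: 24 methyl (2E,6Z)-3,7-dimethyl-8-[(2R)-4-methyl-5-oxo-2,5-dihydrofuran-2-yl]-6-[(2E,4E)-5-(pinacolboryl)penta-2,4-dien-2-yl]octa-2,6-dienoate, via hydroxy enoate 23 (not isolated)
Conditions: HF·pyridine, pyridine, THF, 0 °C → rt
Reagents that add atoms: none
Why: Desilylation liberates the (Z)-γ-hydroxy enoate, which lactonises spontaneously to the α-methylbutenolide with the C6 stereocentre unchanged.

Step 13
Reactants: 24 butenolide-tethered (E,E)-dienylboronate
Product: 26 methyl (13E)-3α-hydroxy-19-oxo-6β,19-epoxylabda-1,8,13-trien-15-oate, via allylboronate cycloadduct 25 (not isolated)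
Conditions: PhMe (0.005 M), BHT (cat.), 150 °C, sealed tube; then THF, pH 7 phosphate buffer, H2O2 (30% aq.), 0 °C → rt
Reagents that add atoms: hydrogen peroxide, OO
Why: Intramolecular Diels–Alder reaction (type 1 IMDA of a 1,7,9-decatriene; closest precedents are thermal IMDA reactions of tethered butenolides and the cycloaddition/oxidation chemistry of 1-boryl-1,3-dienes): the E,E-dienylboronate adds across the butenolide C4=C5 bond in one concerted, asynchronous [4+2] event that makes C5–C10 and C3–C4. Ring B closes as the six-membered tether ring (C5 to C10 through C6–C9, the Z-C8=C9 bond holding the ends together) and ring A as the cyclohexene of the cycloadduct. The diene can reach only the face of the butenolide on which C7 leaves C6, so the R centre at C6 sets C5 and C4 (H5 cis to H6, the C4 methyl α and the lactone carbonyl C19 β); the E,E geometry puts the C10 methyl inside and boron outside, which fixes C20 and the C3 substituent trans to each other. The step needs the lactone-exo mode, the one that gives the trans-decalin with C20 syn to the lactone; it is expected to be at least competitive because the α-methylbutenolide and the weakly polarised boryl diene give little endo bias under uncatalysed conditions, while the endo mode pays a methyl/methyl contact between C20 and the C4 methyl and must stack the diene on the lactone face already occupied by C7. Oxidation of allylic boronate 25 with retention then gives the 3α-hydroxyl, so C3, C4, C5 and C10 and both rings come from one operation.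

Step 14
Reactants: 26 methyl (13E)-3α-hydroxy-19-oxo-6β,19-epoxylabda-1,8,13-trien-15-oate
Product: 27 methyl (13E)-3α-hydroxy-19-oxo-6β,19-epoxylabda-8,13-dien-15-oate
Conditions: 2-nitrobenzenesulfonylhydrazide (NBSH), Et3N, CH2Cl2, rt
Reagents that add atoms: none
Why: Diimide generated in situ reduces the cis-disubstituted C1=C2 bond by syn hydrogen transfer much faster than the tetrasubstituted C8=C9 bond or the conjugated trisubstituted enoate, and creates no stereocentre.

Step 15
Reactants: 27 methyl (13E)-3α-hydroxy-19-oxo-6β,19-epoxylabda-8,13-dien-15-oate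
Product: 28 (13E)-labda-8,13-diene-3α,6β,15,19-tetraol
Conditions: LiAlH4, THF, 0 °C → rt; Rochelle salt work-up
Reagents that add atoms: none
Why: LiAlH4 reduces the γ-lactone to the 6β,19-diol and the enoate to the (E)-allylic alcohol by 1,2-reduction, with all stereocentres untouched.

Step 16
Reactants: 28 (13E)-labda-8,13-diene-3α,6β,15,19-tetraol
Product: 29 (13E)-3α,6β,19-trihydroxylabda-8,13-dien-15-al
Conditions: MnO2 (20 equiv), CH2Cl2, rt
Reagents that add atoms: none
Why: MnO2 oxidises only the allylic primary alcohol at C15 to the (E)-enal, which keeps this position out of the acylation and sets up the final oxidation.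

Step 17
Reactants: 29 (13E)-3α,6β,19-trihydroxylabda-8,13-dien-15-al; 30 3-methylbutanoic anhydride
Product: 31 (13E)-6β-hydroxy-3α,19-bis(3-methylbutanoyloxy)labda-8,13-dien-15-al
Conditions: 30 (2.3 equiv), DMAP (0.3 equiv), Et3N, CH2Cl2, 0 °C → rt
Reagents that add atoms: none
Why: DMAP-catalysed acylation with a limited amount of anhydride should esterify the primary 19-OH and the secondary 3α-OH, while the 6β-OH, syn-diaxial to C20 and to the C19 substituent, is the most hindered hydroxyl and should stay free.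

Step 18
Reactants: 31 (13E)-6β-hydroxy-3α,19-bis(3-methylbutanoyloxy)labda-8,13-dien-15-al
Product: 32 (13E)-6β-hydroxy-3α,19-bis(3-methylbutanoyloxy)labda-8,13-dien-15-oic acid (CNP0333611.1)
Conditions: NaClO2, NaH2PO4, 2-methyl-2-butene, t-BuOH–H2O (3:1), 0 °C → rt
Reagents that add atoms: sodium chlorite, [Na+].[O-]Cl=O
Why: Pinnick (Lindgren–Kraus) oxidation converts the enal into the acid under buffered conditions that leave the two esters, the free secondary alcohol and both alkene geometries untouched.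

## Compound list

1 | (R)-glycidyl butanoate | CCCC(=O)OC[C@H]1CO1 | starting material
2 | (2S)-2-hydroxy-3-iodopropyl butanoate | CCCC(=O)OC[C@H](O)CI | intermediate
3 | (2S)-2-(tert-butyldimethylsilyloxy)-3-iodopropyl butanoate | CCCC(=O)OC[C@H](O[Si](C)(C)C(C)(C)C)CI | intermediate
4 | but-2-yn-1-ol | CC#CCO | starting material
5 | vinylmagnesium bromide | C=C[Mg]Br | starting material
6 | cyclic alkenylmagnesium alkoxide (oxamagnesacycle, not isolated) | C=CC1=C(C)[Mg]OC1 | intermediate
7 | (2Z)-2-ethenyl-3-iodobut-2-en-1-ol | OC/C(C=C)=C(\I)C | intermediate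
8 | methyl but-2-ynoate | CC#CC(=O)OC | starting material
9 | B-[(3Z)-3-(hydroxymethyl)-4-iodopent-3-en-1-yl]-9-BBN (not isolated) | C/C(I)=C(\CCB1C2CCCC1CCC2)CO | intermediate
10 | methyl (2E,6Z)-6-(hydroxymethyl)-7-iodo-3-methylocta-2,6-dienoate | COC(=O)/C=C(\C)CC/C(CO)=C(/I)C | intermediate
11 | methyl (2E,6Z)-6-formyl-7-iodo-3-methylocta-2,6-dienoate | COC(=O)/C=C(\C)CC/C(C=O)=C(/I)C | intermediate
12 | [(2S)-3-(butanoyloxy)-2-(tert-butyldimethylsilyloxy)propyl]zinc iodide (not isolated) | CCCC(=O)OC[C@H](O[Si](C)(C)C(C)(C)C)C[Zn]I | intermediate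
13 | methyl (2E,6Z,9R)-10-(butanoyloxy)-9-(tert-butyldimethylsilyloxy)-6-formyl-3,7-dimethyldeca-2,6-dienoate | COC(=O)/C=C(\C)CC/C(C=O)=C(/C[C@@H](O[Si](C)(C)C(C)(C)C)COC(=O)CCC)C | intermediate
14 | methyl (2E,6Z,9R)-10-(butanoyloxy)-9-(tert-butyldimethylsilyloxy)-6-ethynyl-3,7-dimethyldeca-2,6-dienoate (not isolated) | COC(=O)/C=C(\C)CC/C(C#C)=C(/C[C@@H](O[Si](C)(C)C(C)(C)C)COC(=O)CCC)C | intermediate
15 | methyl (2E,6Z,9R)-9-(tert-butyldimethylsilyloxy)-6-ethynyl-10-hydroxy-3,7-dimethyldeca-2,6-dienoate | COC(=O)/C=C(\C)CC/C(C#C)=C(/C[C@@H](O[Si](C)(C)C(C)(C)C)CO)C | intermediate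
16 | (E)-alkenyl(dimethyl)alane of 15, hydroxyl as dimethylaluminium alkoxide (not isolated) | C[Al](C)/C=C(\C)/C(CC/C(C)=C/C(=O)OC)=C(/C)C[C@@H](O[Si](C)(C)C(C)(C)C)CO[Al](C)C | intermediate
17 | methyl (2E,6Z,9R)-9-(tert-butyldimethylsilyloxy)-10-hydroxy-6-[(1E)-1-iodoprop-1-en-2-yl]-3,7-dimethyldeca-2,6-dienoate | I/C=C(\C)/C(CC/C(C)=C/C(=O)OC)=C(/C)C[C@@H](O[Si](C)(C)C(C)(C)C)CO | intermediate
18 | (E)-1,2-bis(4,4,5,5-tetramethyl-1,3,2-dioxaborolan-2-yl)ethene | CC1(C)OB(/C=C/B2OC(C)(C)C(C)(C)O2)OC1(C)C | starting material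
19 | methyl (2E,6Z,9R)-9-(tert-butyldimethylsilyloxy)-10-hydroxy-3,7-dimethyl-6-[(2E,4E)-5-(pinacolboryl)penta-2,4-dien-2-yl]deca-2,6-dienoate | CC1(C)OB(/C=C/C=C(\C)/C(CC/C(C)=C/C(=O)OC)=C(/C)C[C@@H](O[Si](C)(C)C(C)(C)C)CO)OC1(C)C | intermediate
20 | methyl (2E,6Z,9R)-9-(tert-butyldimethylsilyloxy)-3,7-dimethyl-10-oxo-6-[(2E,4E)-5-(pinacolboryl)penta-2,4-dien-2-yl]deca-2,6-dienoate | CC1(C)OB(/C=C/C=C(\C)/C(CC/C(C)=C/C(=O)OC)=C(/C)C[C@@H](O[Si](C)(C)C(C)(C)C)C=O)OC1(C)C | intermediate
21 | methyl 2-[bis(2,2,2-trifluoroethoxy)phosphoryl]propanoate | COC(=O)C(C)P(=O)(OCC(F)(F)F)OCC(F)(F)F | starting material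
22 | dimethyl (2Z,4R,6Z,10E)-4-(tert-butyldimethylsilyloxy)-2,6,10-trimethyl-7-[(2E,4E)-5-(pinacolboryl)penta-2,4-dien-2-yl]dodeca-2,6,10-trienedioate | CC1(C)OB(/C=C/C=C(\C)/C(CC/C(C)=C/C(=O)OC)=C(/C)C[C@@H](O[Si](C)(C)C(C)(C)C)/C=C(/C)C(=O)OC)OC1(C)C | intermediate
23 | dimethyl (2Z,4R,6Z,10E)-4-hydroxy-2,6,10-trimethyl-7-[(2E,4E)-5-(pinacolboryl)penta-2,4-dien-2-yl]dodeca-2,6,10-trienedioate (not isolated) | CC1(C)OB(/C=C/C=C(\C)/C(CC/C(C)=C/C(=O)OC)=C(/C)C[C@@H](O)/C=C(/C)C(=O)OC)OC1(C)C | intermediate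
24 | methyl (2E,6Z)-3,7-dimethyl-8-[(2R)-4-methyl-5-oxo-2,5-dihydrofuran-2-yl]-6-[(2E,4E)-5-(pinacolboryl)penta-2,4-dien-2-yl]octa-2,6-dienoate | CC1(C)OB(/C=C/C=C(\C)/C(CC/C(C)=C/C(=O)OC)=C(/C)C[C@H]2OC(=O)C(C)=C2)OC1(C)C | intermediate
25 | methyl (13E)-19-oxo-3α-(pinacolboryl)-6β,19-epoxylabda-1,8,13-trien-15-oate (not isolated) | CC1=C(CC/C(C)=C/C(=O)OC)[C@@]2(C)C=C[C@@H](B4OC(C)(C)C(C)(C)O4)[C@]3(C)C(=O)O[C@H](C1)[C@H]23 | intermediate
26 | methyl (13E)-3α-hydroxy-19-oxo-6β,19-epoxylabda-1,8,13-trien-15-oate | CC1=C(CC/C(C)=C/C(=O)OC)[C@@]2(C)C=C[C@@H](O)[C@]3(C)C(=O)O[C@H](C1)[C@H]23 | intermediate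
27 | methyl (13E)-3α-hydroxy-19-oxo-6β,19-epoxylabda-8,13-dien-15-oate | CC1=C(CC/C(C)=C/C(=O)OC)[C@@]2(C)CC[C@@H](O)[C@]3(C)C(=O)O[C@H](C1)[C@H]23 | intermediate
28 | (13E)-labda-8,13-diene-3α,6β,15,19-tetraol | CC1=C(CC/C(C)=C/CO)[C@@]2(C)CC[C@@H](O)[C@](C)(CO)[C@@H]2[C@H](O)C1 | intermediate
29 | (13E)-3α,6β,19-trihydroxylabda-8,13-dien-15-al | CC1=C(CC/C(C)=C/C=O)[C@@]2(C)CC[C@@H](O)[C@](C)(CO)[C@@H]2[C@H](O)C1 | intermediate
30 | 3-methylbutanoic anhydride | CC(C)CC(=O)OC(=O)CC(C)C | starting material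
31 | (13E)-6β-hydroxy-3α,19-bis(3-methylbutanoyloxy)labda-8,13-dien-15-al | CC1=C(CC/C(C)=C/C=O)[C@@]2(C)CC[C@@H](OC(=O)CC(C)C)[C@](C)(COC(=O)CC(C)C)[C@@H]2[C@H](O)C1 | intermediate
32 | (13E)-6β-hydroxy-3α,19-bis(3-methylbutanoyloxy)labda-8,13-dien-15-oic acid (CNP0333611.1) | CC1=C(CC/C(C)=C/C(=O)O)[C@@]2(C)CC[C@@H](OC(=O)CC(C)C)[C@](C)(COC(=O)CC(C)C)[C@@H]2[C@H](O)C1 | target

## Step count and risks

Total step count: 18. Longest linear sequence: 16 steps (steps 3–18, from but-2-yn-1-ol); steps 1–2 prepare the C5–C7 fragment.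

**Step 13 (the cycloaddition) is the weakest point.** The face of the dienophile is fixed by C6, but the exo/endo partition is not: the cycloaddition may run through the lactone-endo transition state, with the diene stacked over the lactone, which would give the cis-fused adduct epimeric at C3 and C10. The weakly activated tetraene may also react slowly enough to decompose. The fallback changes the dienophile so that the endo rule works for the trans ring fusion, by carrying C18 as a formyl group. It sets out from aldehyde 20: Still–Gennari olefination with methyl bis(2,2,2-trifluoroethyl)phosphonoacetate would give the (Z)-enoate F1, and HF·pyridine the α-unsubstituted butenolide F2. Morita–Baylis–Hillman hydroxymethylation (aqueous formaldehyde, DMAP) would give the hydroxymethyl butenolide F3, and MnO2 the 3-formylbutenolide F4. F4 is a doubly activated dienophile that should cyclise near room temperature with the formyl group (cis to H5, the stronger acceptor) endo, and hence tether and lactone exo, to the boronate aldehyde F5. Tosylhydrazone F6 (TsNHNH2) and reduction with catecholborane/NaOAc would turn C18 into the methyl group; the fallback comes back to the route at boronate 25, which is oxidised as in step 13.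

**Step 9 (Suzuki coupling with the symmetrical bis-boronate).** Double coupling to oligomers, or protodeboronation of the sensitive trienylboronate under aqueous base, may erode the yield. The fallback sets out from iodide 17: Sonogashira coupling with trimethylsilylacetylene (Pd(PPh3)2Cl2, CuI, Et3N) would give the silyl dienyne F7, K2CO3/MeOH the terminal dienyne F8, and Cp2Zr(H)Cl-catalysed syn hydroboration with pinacolborane the (E)-alkenylboronate; it comes back at compound 19.

**Step 17 (site-selective acylation).** Selectivity may be lost through over-acylation at the hindered 6β-hydroxyl or incomplete acylation of the axial 3α-hydroxyl. The fallback protects the syn-diaxial 6,19-diol temporarily as a ring. It sets out from 29: t-Bu2Si(OTf)2/2,6-lutidine can bridge only O6 and O19 and would give the silylene F9; isovaleric anhydride/DMAP would give the 3-isovalerate F10; HF·pyridine would free the diol F11; isovaleryl chloride with 2,4,6-collidine at −40 °C should acylate only the primary 19-hydroxyl, and the fallback comes back at compound 31.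

Further compounds
F1 | step 13 | methyl (2E,6Z)-3,7-dimethyl-… (Z)-enoate without the C4 methyl: dimethyl (2Z,4R,6Z,10E)-4-(tert-butyldimethylsilyloxy)-6,10-dimethyl-7-[(2E,4E)-5-(pinacolboryl)penta-2,4-dien-2-yl]dodeca-2,6,10-trienedioate | CC1(C)OB(/C=C/C=C(\C)/C(CC/C(C)=C/C(=O)OC)=C(/C)C[C@@H](O[Si](C)(C)C(C)(C)C)/C=C\C(=O)OC)OC1(C)C
F2 | step 13 | methyl (2E,6Z)-3,7-dimethyl-8-[(2R)-5-oxo-2,5-dihydrofuran-2-yl]-6-[(2E,4E)-5-(pinacolboryl)penta-2,4-dien-2-yl]octa-2,6-dienoate | CC1(C)OB(/C=C/C=C(\C)/C(CC/C(C)=C/C(=O)OC)=C(/C)C[C@H]2OC(=O)C=C2)OC1(C)C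
F3 | step 13 | methyl (2E,6Z)-8-[(2R)-4-(hydroxymethyl)-5-oxo-2,5-dihydrofuran-2-yl]-3,7-dimethyl-6-[(2E,4E)-5-(pinacolboryl)penta-2,4-dien-2-yl]octa-2,6-dienoate | CC1(C)OB(/C=C/C=C(\C)/C(CC/C(C)=C/C(=O)OC)=C(/C)C[C@H]2OC(=O)C(CO)=C2)OC1(C)C
F4 | step 13 | methyl (2E,6Z)-8-[(2R)-4-formyl-5-oxo-2,5-dihydrofuran-2-yl]-3,7-dimethyl-6-[(2E,4E)-5-(pinacolboryl)penta-2,4-dien-2-yl]octa-2,6-dienoate | CC1(C)OB(/C=C/C=C(\C)/C(CC/C(C)=C/C(=O)OC)=C(/C)C[C@H]2OC(=O)C(C=O)=C2)OC1(C)C
F5 | step 13 | methyl (13E)-18,19-dioxo-3α-(pinacolboryl)-6β,19-epoxylabda-1,8,13-trien-15-oate | CC1=C(CC/C(C)=C/C(=O)OC)[C@@]2(C)C=C[C@@H](B4OC(C)(C)C(C)(C)O4)[C@]3(C=O)C(=O)O[C@H](C1)[C@H]23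
F6 | step 13 | 18-tosylhydrazone of F5 | CC1=C(CC/C(C)=C/C(=O)OC)[C@@]2(C)C=C[C@@H](B4OC(C)(C)C(C)(C)O4)[C@]3(C=NNS(=O)(=O)c5ccc(C)cc5)C(=O)O[C@H](C1)[C@H]23
F7 | step 9 | methyl (2E,6Z,9R)-9-(tert-butyldimethylsilyloxy)-10-hydroxy-3,7-dimethyl-6-[(2E)-5-(trimethylsilyl)pent-2-en-4-yn-2-yl]deca-2,6-dienoate | C[Si](C)(C)C#C/C=C(\C)/C(CC/C(C)=C/C(=O)OC)=C(/C)C[C@@H](O[Si](C)(C)C(C)(C)C)CO
F8 | step 9 | methyl (2E,6Z,9R)-9-(tert-butyldimethylsilyloxy)-10-hydroxy-3,7-dimethyl-6-[(2E)-pent-2-en-4-yn-2-yl]deca-2,6-dienoate | C#C/C=C(\C)/C(CC/C(C)=C/C(=O)OC)=C(/C)C[C@@H](O[Si](C)(C)C(C)(C)C)CO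
F9 | step 17 | (13E)-6β,19-O-(di-tert-butylsilylene)-3α-hydroxylabda-8,13-dien-15-al | CC1=C(CC/C(C)=C/C=O)[C@@]2(C)CC[C@@H](O)[C@]3(C)CO[Si](C(C)(C)C)(C(C)(C)C)O[C@H](C1)[C@H]23
F10 | step 17 | (13E)-6β,19-O-(di-tert-butylsilylene)-3α-(3-methylbutanoyloxy)labda-8,13-dien-15-al | CC1=C(CC/C(C)=C/C=O)[C@@]2(C)CC[C@@H](OC(=O)CC(C)C)[C@]3(C)CO[Si](C(C)(C)C)(C(C)(C)C)O[C@H](C1)[C@H]23
F11 | step 17 | (13E)-6β,19-dihydroxy-3α-(3-methylbutanoyloxy)labda-8,13-dien-15-al | CC1=C(CC/C(C)=C/C=O)[C@@]2(C)CC[C@@H](OC(=O)CC(C)C)[C@](C)(CO)[C@@H]2[C@H](O)C1
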